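## Retrosynthetic overview

1. Target 8 ⇒ diol 7 (benzoylation of the primary OH) ⇒ α-hydroxy aldehyde 6 (reduction).
2. Key disconnection: 6 ⇒ 2-hydroxycyclohept-4-enone 5 by an α-ketol 1,2-carbon shift. C3 moves from C2 to C1, the seven-membered ring contracts to the cyclohexene, and C2 becomes the exocyclic CH2O carbon.
3. 5 ⇒ meso cis-diepoxide 2 by two SN2 carboxylate openings (benzoate at C6 under chiral-acid control, acetate at C3), with acetylation of the 7-OH in between.
4. 2 ⇒ tropone 1 by double nucleophilic epoxidation. Tropone supplies all seven core carbons; the acyl groups come from reagents.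
5. Ring order: the seven-membered carbocycle is bought, two oxiranes are made and opened, and the six-membered ring is formed last by contraction.

Assumption: (R)-TRIP, i.e. (R)-3,3′-bis(2,4,6-triisopropylphenyl)-1,1′-binaphthyl-2,2′-diyl hydrogen phosphate, is taken to direct benzoate to C6 as drawn in 3; if the sense is the opposite, the two catalyst enantiomers of steps 2 and 3 are exchanged.

Numbering: compounds 2–5 use cycloheptenone numbering (C1 = C=O); compounds 6–8 use cyclohexene numbering (C1 = quaternary carbinol, C3=C4 alkene).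

## Route

Step 1
Reactants: 1 tropone (cyclohepta-2,4,6-trien-1-one)
Product: 2 meso-(2R,3R,6S,7S)-2,3:6,7-diepoxycyclohept-4-en-1-one
Conditions: t-BuOOH (2.5 equiv), DBU (1.2 equiv), CH2Cl2, −20 → 0 °C; chromatography
Reagents that add atoms: tert-butyl hydroperoxide CC(C)(C)OO
Why: Double Weitz–Scheffer nucleophilic epoxidation (conjugate addition of t-BuOO− then ring closure) attacks only the two electron-poor enone C=C bonds and leaves the isolated 4,5-alkene, and the meso cis-diepoxide (both oxirane oxygens on one face, no absolute configuration set yet) is separated from the C2-symmetric trans isomer.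

Step 2
Reactants: 2 meso cis-diepoxide
Product: 4 (2R,3R,6R,7S)-7-acetoxy-6-(benzoyloxy)-2,3-epoxycyclohept-4-en-1-one, via hydroxy benzoate 3 (not isolated)
Conditions: PhCO2H (1.05 equiv), (R)-TRIP (5 mol %), toluene, 0 °C → rt; then Ac2O, pyridine, DMAP (cat.), 0 °C
Reagents that add atoms: benzoic acid OC(=O)c1ccccc1; acetic anhydride CC(=O)OC(C)=O
Why: Chiral-phosphoric-acid-catalysed desymmetrising carboxylysis (asymmetric epoxide ring opening) of the meso diepoxide, in which benzoate attacks the allylic, ketone-remote C6 of one enantiotopic oxirane with SN2 inversion and so sets 6R and 7S and the absolute configuration of the whole route, followed by in-flask acetylation that caps the 7-OH so it cannot take part in the later ketol shift.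

Step 3
Reactants: 4 epoxy acetate benzoate
Product: 5 (2R,3S,6R,7S)-3,7-diacetoxy-6-(benzoyloxy)-2-hydroxycyclohept-4-en-1-one
Conditions: AcOH (3 equiv), (S)-TRIP (5 mol %), toluene, rt
Reagents that add atoms: acetic acid CC(=O)O
Why: Acid-catalysed SN2 opening of the remaining vinyl oxirane by acetic acid at the allylic C3 (inversion, matched catalyst enantiomer) gives the trans 2-hydroxy-3-acetate, which sets 3S and leaves the 2-OH next to the ketone as the only free hydroxyl.

Step 4
Reactants: 5 α-ketol
Product: 7 (1R,2S,5R,6S)-2,6-diacetoxy-5-(benzoyloxy)-1-(hydroxymethyl)cyclohex-3-en-1-ol, via aldehyde 6 (not isolated)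
Conditions: Sc(OTf)3 (10 mol %), 4 Å MS, CH2Cl2, 0 °C → rt; then NaBH4, MeOH, −40 °C; AcOH quench
Reagents that add atoms: none
Why: Proposed new method: a Sc(OTf)3-catalysed α-ketol (acyloin) 1,2-carbon shift run in the ring-contracting ketone-to-aldehyde direction on a fully acylated 2-hydroxycycloheptenone and made irreversible by in-flask borohydride capture, in which scandium holds O1 and O2 in a cisoid five-membered chelate, the allylic C2–C3 σ bond lies over the C1 π* orbital and migrates suprafacially with retention at C3 so that the new tertiary OH ends on the ring face that carried the 2-OH (1R), with relief of seven-ring strain as driving force, the closest known reactions being Lewis-acid α-ketol rearrangements (steroid D-homoannulation, cisoid-chelate model) and the Bílik ketose-to-branched-aldose carbon shift.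

Step 5
Reactants: 7 diol
Product: 8 [(1R,2S,5R,6S)-2,6-diacetoxy-5-(benzoyloxy)-1-hydroxycyclohex-3-en-1-yl]methyl benzoate
Conditions: BzCl (1.1 equiv), pyridine, CH2Cl2, −20 → 0 °C
Reagents that add atoms: benzoyl chloride O=C(Cl)c1ccccc1
Why: Schotten–Baumann-type O-acylation in which the primary alcohol is benzoylated while the tertiary 1-OH is inert, and no stereocentre is touched.

## Compound list

1 | tropone (cyclohepta-2,4,6-trien-1-one) | O=C1C=CC=CC=C1 | starting material
2 | meso-(2R,3R,6S,7S)-2,3:6,7-diepoxycyclohept-4-en-1-one (cis-diepoxide) | O=C1[C@@H]2O[C@@H]2C=C[C@@H]3O[C@H]13 | intermediate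
3 | (2R,3R,6R,7S)-6-(benzoyloxy)-2,3-epoxy-7-hydroxycyclohept-4-en-1-one | O=C1[C@@H]2O[C@@H]2C=C[C@@H](OC(=O)c3ccccc3)[C@@H]1O | intermediate
4 | (2R,3R,6R,7S)-7-acetoxy-6-(benzoyloxy)-2,3-epoxycyclohept-4-en-1-one | O=C1[C@@H]2O[C@@H]2C=C[C@@H](OC(=O)c3ccccc3)[C@@H]1OC(C)=O | intermediate
5 | (2R,3S,6R,7S)-3,7-diacetoxy-6-(benzoyloxy)-2-hydroxycyclohept-4-en-1-one | O=C1[C@H](O)[C@@H](OC(C)=O)C=C[C@@H](OC(=O)c2ccccc2)[C@@H]1OC(C)=O | intermediate
6 | (1R,2S,5R,6S)-2,6-diacetoxy-5-(benzoyloxy)-1-hydroxycyclohex-3-ene-1-carbaldehyde | O=C[C@@]1(O)[C@@H](OC(C)=O)C=C[C@@H](OC(=O)c2ccccc2)[C@@H]1OC(C)=O | intermediate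
7 | (1R,2S,5R,6S)-2,6-diacetoxy-5-(benzoyloxy)-1-(hydroxymethyl)cyclohex-3-en-1-ol | OC[C@@]1(O)[C@@H](OC(C)=O)C=C[C@@H](OC(=O)c2ccccc2)[C@@H]1OC(C)=O | intermediate
8 | [(1R,2S,5R,6S)-2,6-diacetoxy-5-(benzoyloxy)-1-hydroxycyclohex-3-en-1-yl]methyl benzoate | O=C(OC[C@@]1(O)[C@@H](OC(C)=O)C=C[C@@H](OC(=O)c2ccccc2)[C@@H]1OC(C)=O)c1ccccc1 | target

## Step count and risks

Total step count: 5. Longest linear sequence: 5 (fully linear from tropone).

**Step 1 (most likely to fail).** Nothing in tropone biases the second epoxidation to the face of the first, so cis (meso) and trans isomers are expected in comparable amounts. The mono-epoxide may also drift to tropolone or salicylaldehyde.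

Fallback, from 1 back to 2, with the cis relationship enforced by a peroxide bridge: 1 is reduced with LiAlH4 (Et2O, 0 °C, mild acidic work-up) to cyclohepta-3,5-dien-1-one F1. Sensitised photo-oxygenation (O2, tetraphenylporphyrin, hν, CH2Cl2, 0 °C) gives meso-6,7-dioxabicyclo[3.2.2]non-8-en-3-one F2. Thiourea in MeOH cleaves the O–O bond to meso-(3R,6S)-3,6-dihydroxycyclohept-4-en-1-one F3. Bromination at both α-carbons anti to the neighbouring hydroxyls (PhNMe3Br3, THF, 0 °C) gives meso-(2R,3S,6R,7S)-2,7-dibromo-3,6-dihydroxycyclohept-4-en-1-one F4. K2CO3 in MeOH at 0 °C closes both trans-bromohydrins to the cis-diepoxide 2.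

**Step 4 (the proposed new step).** The shift could stall at the ketol, a 1,2-hydride shift could compete, the 3-acetate could migrate to O2 or eliminate, and the acetates could move to the new primary OH during reduction. A hydride shift followed by carbon shift under the same chelate leads to the same product, so it is not expected to erode the stereochemistry.

Fallback with known chemistry, from 5 back to 7: 5 is oxidised with Dess–Martin periodinane (CH2Cl2, NaHCO3) to (3S,6R,7S)-3,7-diacetoxy-6-(benzoyloxy)cyclohept-4-ene-1,2-dione F6. Benzilic acid rearrangement of its hydrate (aqueous NaHCO3, THF, 0 °C → rt), the textbook irreversible seven-to-six contraction, gives (1R,2S,5R,6S)-2,6-diacetoxy-5-(benzoyloxy)-1-hydroxycyclohex-3-ene-1-carboxylic acid F7. Either acyl shift gives this constitution; the C1 epimer, if formed, is separated. BH3·THF at 0 °C reduces the carboxylic acid in the presence of the esters to diol 7.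

**Step 2.** The enantioselectivity and sense of the acid catalyst on this unprecedented bis(vinyl-epoxy) ketone are untested. Double opening is possible, and base-induced loss of benzoate from the β-acyloxy ketone could occur during acetylation.

Fallback, from 2 back to 4, by enzymatic kinetic resolution instead of catalytic desymmetrisation: 2 is opened once with benzoic acid under achiral acid catalysis (diphenyl phosphate, toluene). This gives racemic hydroxy benzoate, that is 3 together with its enantiomer (2S,3S,6S,7R)-6-(benzoyloxy)-2,3-epoxy-7-hydroxycyclohept-4-en-1-one F5. Candida antarctica lipase B with vinyl acetate (tert-butyl methyl ether, 30 °C) acetylates 3 selectively to 4 and leaves F5 behind (at most 50 %).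

## Further compounds

F1 | step 1 | cyclohepta-3,5-dien-1-one | O=C1CC=CC=CC1
F2 | step 1 | meso-6,7-dioxabicyclo[3.2.2]non-8-en-3-one | O=C1C[C@@H]2C=C[C@H](C1)OO2
F3 | step 1 | meso-(3R,6S)-3,6-dihydroxycyclohept-4-en-1-one | O=C1C[C@@H](O)C=C[C@@H](O)C1
F4 | step 1 | meso-(2R,3S,6R,7S)-2,7-dibromo-3,6-dihydroxycyclohept-4-en-1-one | O=C1[C@H](Br)[C@@H](O)C=C[C@@H](O)[C@@H]1Br
F5 | step 2 | (2S,3S,6S,7R)-6-(benzoyloxy)-2,3-epoxy-7-hydroxycyclohept-4-en-1-one | O=C1[C@H]2O[C@H]2C=C[C@H](OC(=O)c3ccccc3)[C@H]1O
F6 | step 4 | (3S,6R,7S)-3,7-diacetoxy-6-(benzoyloxy)cyclohept-4-ene-1,2-dione | O=C1C(=O)[C@@H](OC(C)=O)C=C[C@@H](OC(=O)c2ccccc2)[C@@H]1OC(C)=O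
F7 | step 4 | (1R,2S,5R,6S)-2,6-diacetoxy-5-(benzoyloxy)-1-hydroxycyclohex-3-ene-1-carboxylic acid | OC(=O)[C@@]1(O)[C@@H](OC(C)=O)C=C[C@@H](OC(=O)c2ccccc2)[C@@H]1OC(C)=O
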